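**Retrosynthetic overview** (ring 1 = cyclopentane, ring 2 = pyrrolidine, ring 3 = piperidine, ring 4 = lactone, ring 5 = cyclohexane, ring 6 = cyclopentene)
1. 27 ⇐ N-oxidation of amine 26; lactone ring 4 ⇐ carbon–oxygen bond by acid SN1 lactonisation of the tertiary carbinol/tert-butyl ester 24, steered by the closed piperidine.
2. Piperidine ring 3 ⇐ key carbon–nitrogen bond: stereoinvertive intramolecular amination of the allylic alcohol in 22 (new ammonium-Mitsunobu variant).
3. 22 ⇐ aldol/reduction union of enone 5 (rings 5 + 6) with amino ketone 19 (rings 1 + 2).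
4. 19 ⇐ cyclopentenone 6 (conjugate addition/triflation, allylic chlorination, N-alkylation, Heck acetylation, tandem aza-Michael/Michael, hydrogenation); 5 ⇐ cyclohexenone 1 (conjugate addition, aldol condensation).
5. Ring order: rings 1 and 5 are bought; ring 6 (step 2) and ring 2 (step 7) are closed in the fragments, then ring 3 (step 10), then ring 4 (step 11).

Assumption 1: the enantiomer of each chiral diphosphine (Taniaphos in step 1, Josiphos in step 3) is the one that gives (S)-3 and (S)-9.
Assumption 2: the tertiary carbinol carbon made in step 9 is carried as both epimers (no stereo mark at that atom in 21–25 and F2), because step 11 resets it.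

Step 1
Reactants: 1 cyclohex-2-en-1-one; 2 [2-(1,3-dioxolan-2-yl)ethyl]magnesium bromide
Product: 3 (3S)-3-[2-(1,3-dioxolan-2-yl)ethyl]cyclohexan-1-one
Conditions: CuCl (5 mol%), Taniaphos (6 mol%), Et2O, 0 °C; aq NH4Cl
Reagents that add atoms: none
Why: copper-catalysed asymmetric conjugate addition of a Grignard reagent to a cyclic enone; the chiral diphosphine–copper complex selects one enone face and sets the future ring 5/ring 6 fusion stereocentre.

Step 2
Reactants: 3 (3S)-3-[2-(1,3-dioxolan-2-yl)ethyl]cyclohexan-1-one
Product: 5 (7aS)-1,2,5,6,7,7a-hexahydro-4H-inden-4-one, via keto aldehyde 4 (not isolated)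
Conditions: 2 M HCl, THF, 60 °C
Reagents that add atoms: none
Why: acetal hydrolysis then intramolecular aldol condensation (cyclopentene annulation) through the ketone α-carbon next to the side chain closes ring 6; the stereocentre is not enolisable and is retained.

Step 3
Reactants: 6 cyclopent-2-en-1-one; 7 (prop-1-en-2-yl)magnesium bromide
Product: 9 (3S)-3-(prop-1-en-2-yl)cyclopent-1-en-1-yl trifluoromethanesulfonate, via magnesium enolate 8 (not isolated)
Conditions: CuBr·SMe2 (5 mol%), Josiphos (6 mol%), t-BuOMe, −78 °C; then PhNTf2, THF, −78 → 0 °C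
Reagents that add atoms: N-phenylbis(trifluoromethanesulfonimide), O=S(=O)(N(c1ccccc1)S(=O)(=O)C(F)(F)F)C(F)(F)F
Why: copper-catalysed asymmetric conjugate addition sets the ring 1 stereocentre, and O-triflation of the regiodefined magnesium enolate (enolate trapping) places the enol triflate double bond next to that centre.

Step 4
Reactants: 9 (3S)-3-(prop-1-en-2-yl)cyclopent-1-en-1-yl trifluoromethanesulfonate
Product: 10 (3S)-3-(3-chloroprop-1-en-2-yl)cyclopent-1-en-1-yl trifluoromethanesulfonate
Conditions: Ca(OCl)2, CO2 (solid), CH2Cl2–H2O, 0 °C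
Reagents that add atoms: calcium hypochlorite, [Ca+2].[O-]Cl.[O-]Cl
Why: ene-type allylic chlorination by hypochlorous acid attacks only the electron-rich 1,1-disubstituted alkene and moves its double bond into the former methyl group, leaving the electron-poor enol triflate and the stereocentre untouched.

Step 5
Reactants: 10 (3S)-3-(3-chloroprop-1-en-2-yl)cyclopent-1-en-1-yl trifluoromethanesulfonate; 11 benzyl carbamate
Product: 12 benzyl N-{2-[(1S)-3-{[(trifluoromethyl)sulfonyl]oxy}cyclopent-2-en-1-yl]prop-2-en-1-yl}carbamate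
Conditions: NaH, NaI (10 mol%), DMF, 0 °C → rt
Reagents that add atoms: none
Why: SN2 N-alkylation of the sodium carbamate by the primary allylic chloride (SN2 and SN2' give the same product) installs the nitrogen atom of ring 2.

Step 6
Reactants: 12 benzyl N-{2-[(1S)-3-{[(trifluoromethyl)sulfonyl]oxy}cyclopent-2-en-1-yl]prop-2-en-1-yl}carbamate; 13 butyl vinyl ether
Product: 15 benzyl N-{2-[(1S)-3-acetylcyclopent-2-en-1-yl]prop-2-en-1-yl}carbamate, via butoxydiene 14 (not isolated)
Conditions: Pd(OAc)2 (3 mol%), dppp (6 mol%), Et3N, DMF, 80 °C; then 1 M HCl, THF, rt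
Reagents that add atoms: water, O
Why: Heck coupling of the enol triflate at the internal carbon of the electron-rich vinyl ether (cationic palladium pathway with a chelating diphosphine), then hydrolysis of the dienol ether, gives the methyl enone without touching the stereocentre.

Step 7
Reactants: 15 benzyl N-{2-[(1S)-3-acetylcyclopent-2-en-1-yl]prop-2-en-1-yl}carbamate; 16 tert-butyl prop-2-enoate
Product: 18 benzyl (3aR,6S,6aS)-6-acetyl-6-(3-tert-butoxy-3-oxopropyl)-3-methylidenehexahydrocyclopenta[b]pyrrole-1(2H)-carboxylate, via potassium enolate 17 (not isolated)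
Conditions: KN(SiMe3)2 (1.05 equiv), THF, −78 → −40 °C; then 16, −78 → 0 °C; aq NH4Cl
Reagents that add atoms: none
Why: tandem aza-Michael/Michael reaction, in which the carbamate anion closes ring 2 by 5-exo-trig carbon–nitrogen bond formation (cis fusion is the only strain-free mode) and the enolate so formed adds to the acrylate on the convex face, anti to the new carbon–nitrogen bond, which sets the N-bearing methine and the quaternary carbon.

Step 8
Reactants: 18 benzyl (3aR,6S,6aS)-6-acetyl-6-(3-tert-butoxy-3-oxopropyl)-3-methylidenehexahydrocyclopenta[b]pyrrole-1(2H)-carboxylate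
Product: 19 tert-butyl 3-[(3S,3aR,6S,6aS)-6-acetyl-3-methyloctahydrocyclopenta[b]pyrrol-6-yl]propanoate
Conditions: H2 (1 atm), 10% Pd/C, EtOAc, rt
Reagents that add atoms: none
Why: heterogeneous hydrogenation adds hydrogen to the exocyclic methylene from the convex face of the cis-fused bicycle, so the methyl group ends on the concave face, and hydrogenolysis removes the benzyloxycarbonyl group in the same operation.

Step 9
Reactants: 5 (7aS)-1,2,5,6,7,7a-hexahydro-4H-inden-4-one; 19 tert-butyl 3-[(3S,3aR,6S,6aS)-6-acetyl-3-methyloctahydrocyclopenta[b]pyrrol-6-yl]propanoate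
Product: 22 tert-butyl 3-[(3S,3aR,6S,6aS)-6-{1-hydroxy-1-[(4S,5S,7aR)-4-hydroxy-2,4,5,6,7,7a-hexahydro-1H-inden-5-yl]ethyl}-3-methyloctahydrocyclopenta[b]pyrrol-6-yl]propanoate (amino diol; carbinol epimers), via lithium dienolate 20 (not isolated), via aldol ketone 21 (not isolated)
Conditions: 5, LiN(i-Pr)2, THF, −78 °C; add 19 premixed with CeCl3 (1.5 equiv), −78 °C; then NaBH4, MeOH, −78 °C; aq NH4Cl
Reagents that add atoms: none
Why: directed aldol addition of the kinetic cross-conjugated lithium dienolate to the CeCl3-activated methyl ketone, with axial attack on the conformationally locked enolate anti to the ring-fusion hydrogen, followed by in situ Luche reduction in which axial hydride delivery anti to the new axial side chain gives the equatorial allylic alcohol cis to that chain.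

Step 10
Reactants: 22 amino diol (name as in step 9)
Product: 24 pentacyclic amino alcohol tert-butyl ester (ring 3 closed; carbinol epimers), via alkoxyphosphonium salt 23 (not isolated)
Conditions: HBF4·OEt2 (1.0 equiv); PPh3, DIAD, toluene–THF, 0 °C → rt; aq NaHCO3
Reagents that add atoms: none
Why: Proposed new method: ammonium-Mitsunobu cyclodehydration, in which the amine is used as its tetrafluoroborate salt so that its N–H (pKa about 11) protonates the PPh3–DIAD betaine and the amine cannot add to the azo ester; the secondary allylic alcohol (the tertiary one is inert) forms the alkoxyphosphonium ion and the released amine displaces Ph3PO in a 6-exo-tet SN2 step with inversion, which closes ring 3 and places nitrogen trans to the carbinol side chain; the closest known reactions are the Mitsunobu cyclodehydration of N-alkyl amino alcohols at primary carbinols and the Fukuyama–Mitsunobu N-alkylation of sulfonamides.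

Step 11
Reactants: 24 pentacyclic amino alcohol tert-butyl ester
Product: 26 hexacyclic amine lactone (N-deoxy target), via hydroxy acid 25 (not isolated)
Conditions: CF3CO2H–CH2Cl2 (1:3), 0 °C → rt; aq NaHCO3
Reagents that add atoms: none
Why: acid-mediated SN1 lactonisation, in which the tert-butyl group leaves as isobutene and the tertiary carbinol ionises to a cation that the carboxyl group can reach only from its own face of ring 3, so both carbinol epimers converge on the cis-fused lactone with the methyl group axial.

Step 12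
Reactants: 26 hexacyclic amine lactone (N-deoxy target)
Product: 27 target N-oxide CNP0566793.5
Conditions: mCPBA (1.05 equiv), CH2Cl2, −20 → 0 °C; basic Al2O3 filtration
Reagents that add atoms: 3-chloroperoxybenzoic acid, OOC(=O)c1cccc(Cl)c1
Why: N-oxidation of a tertiary amine by a peracid; the three rings at nitrogen lock the lone pair in one orientation, so only the target N-oxide diastereomer forms, and the amine reacts faster than the trisubstituted alkene.

**Compound list**
1 | cyclohex-2-en-1-one | O=C1C=CCCC1 | starting material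
2 | [2-(1,3-dioxolan-2-yl)ethyl]magnesium bromide | Br[Mg]CCC1OCCO1 | starting material
3 | (3S)-3-[2-(1,3-dioxolan-2-yl)ethyl]cyclohexan-1-one | O=C1C[C@H](CCC2OCCO2)CCC1 | intermediate
4 | 3-[(1S)-3-oxocyclohexyl]propanal (keto aldehyde) | O=C1C[C@H](CCC=O)CCC1 | intermediate (not isolated)
5 | (7aS)-1,2,5,6,7,7a-hexahydro-4H-inden-4-one | O=C1C2=CCC[C@@H]2CCC1 | intermediate
6 | cyclopent-2-en-1-one | O=C1C=CCC1 | starting material
7 | (prop-1-en-2-yl)magnesium bromide | C=C(C)[Mg]Br | starting material
8 | bromomagnesium (3S)-3-(prop-1-en-2-yl)cyclopent-1-en-1-olate (magnesium enolate) | C=C(C)[C@@H]1C=C(O[Mg]Br)CC1 | intermediate (not isolated)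
9 | (3S)-3-(prop-1-en-2-yl)cyclopent-1-en-1-yl trifluoromethanesulfonate | C=C(C)[C@@H]1C=C(OS(=O)(=O)C(F)(F)F)CC1 | intermediate
10 | (3S)-3-(3-chloroprop-1-en-2-yl)cyclopent-1-en-1-yl trifluoromethanesulfonate | ClCC(=C)[C@@H]1C=C(OS(=O)(=O)C(F)(F)F)CC1 | intermediate
11 | benzyl carbamate | NC(=O)OCc1ccccc1 | starting material
12 | benzyl N-{2-[(1S)-3-{[(trifluoromethyl)sulfonyl]oxy}cyclopent-2-en-1-yl]prop-2-en-1-yl}carbamate | O=C(NCC(=C)[C@@H]1C=C(OS(=O)(=O)C(F)(F)F)CC1)OCc1ccccc1 | intermediate
13 | butyl vinyl ether (1-(ethenyloxy)butane) | C=COCCCC | starting material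
14 | benzyl N-{2-[(1S)-3-(1-butoxyethenyl)cyclopent-2-en-1-yl]prop-2-en-1-yl}carbamate (butoxydiene) | C=C(OCCCC)C1=C[C@@H](C(=C)CNC(=O)OCc2ccccc2)CC1 | intermediate (not isolated)
15 | benzyl N-{2-[(1S)-3-acetylcyclopent-2-en-1-yl]prop-2-en-1-yl}carbamate | CC(=O)C1=C[C@@H](C(=C)CNC(=O)OCc2ccccc2)CC1 | intermediate
16 | tert-butyl prop-2-enoate | C=CC(=O)OC(C)(C)C | starting material
17 | benzyl (3aR,6aS)-3-methylidene-6-[1-(potassiooxy)ethylidene]hexahydrocyclopenta[b]pyrrole-1(2H)-carboxylate (potassium enolate) | C=C1CN(C(=O)OCc2ccccc2)[C@H]2[C@@H]1CCC2=C(C)O[K] | intermediate (not isolated)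
18 | benzyl (3aR,6S,6aS)-6-acetyl-6-(3-tert-butoxy-3-oxopropyl)-3-methylidenehexahydrocyclopenta[b]pyrrole-1(2H)-carboxylate | C=C1CN(C(=O)OCc2ccccc2)[C@H]2[C@@H]1CC[C@]2(C(C)=O)CCC(=O)OC(C)(C)C | intermediate
19 | tert-butyl 3-[(3S,3aR,6S,6aS)-6-acetyl-3-methyloctahydrocyclopenta[b]pyrrol-6-yl]propanoate | C[C@@H]1CN[C@H]2[C@@H]1CC[C@]2(C(C)=O)CCC(=O)OC(C)(C)C | intermediate
20 | lithium (7aR)-2,6,7,7a-tetrahydro-1H-inden-4-olate (kinetic dienolate of 5; same spatial arrangement, the descriptor changes by priority only) | [Li]OC1=CCC[C@H]2CCC=C12 | intermediate (not isolated)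
21 | tert-butyl 3-[(3S,3aR,6S,6aS)-6-{1-hydroxy-1-[(5R,7aR)-4-oxo-2,4,5,6,7,7a-hexahydro-1H-inden-5-yl]ethyl}-3-methyloctahydrocyclopenta[b]pyrrol-6-yl]propanoate (aldol ketone; carbinol epimers) | C[C@@H]1CN[C@H]2[C@@H]1CC[C@@]2(CCC(=O)OC(C)(C)C)C(C)(O)[C@H]1CC[C@H]2CCC=C2C1=O | intermediate (not isolated)
22 | tert-butyl 3-[(3S,3aR,6S,6aS)-6-{1-hydroxy-1-[(4S,5S,7aR)-4-hydroxy-2,4,5,6,7,7a-hexahydro-1H-inden-5-yl]ethyl}-3-methyloctahydrocyclopenta[b]pyrrol-6-yl]propanoate (amino diol; carbinol epimers) | C[C@@H]1CN[C@H]2[C@@H]1CC[C@@]2(CCC(=O)OC(C)(C)C)C(C)(O)[C@H]1CC[C@H]2CCC=C2[C@H]1O | intermediate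
23 | O-triphenylphosphonio derivative of 22 at the allylic secondary oxygen, tetrafluoroborate (alkoxyphosphonium salt) | C[C@@H]1CN[C@H]2[C@@H]1CC[C@@]2(CCC(=O)OC(C)(C)C)C(C)(O)[C@H]1CC[C@H]2CCC=C2[C@H]1O[P+](c1ccccc1)(c1ccccc1)c1ccccc1.F[B-](F)(F)F | intermediate (not isolated)
24 | pentacyclic amino alcohol tert-butyl ester: 22 with the ring 2 nitrogen bonded to the former allylic carbinol carbon with inversion (rings 1, 2, 3, 5, 6 closed; tertiary carbinol epimers; propanoate chain open) | C[C@@H]1CN2[C@H]3C4=CCC[C@@H]4CC[C@@H]3C(C)(O)[C@]4(CCC(=O)OC(C)(C)C)CC[C@H]1[C@@H]42 | intermediate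
25 | free carboxylic acid of 24 (hydroxy acid) | C[C@@H]1CN2[C@H]3C4=CCC[C@@H]4CC[C@@H]3C(C)(O)[C@]4(CCC(=O)O)CC[C@H]1[C@@H]42 | intermediate (not isolated)
26 | hexacyclic tertiary amine lactone (N-deoxy target; cis-fused lactone, methyl on the carbinol carbon axial) | C[C@@H]1CN2[C@H]3C4=CCC[C@@H]4CC[C@@H]3[C@@]3(C)OC(=O)CC[C@]34CC[C@H]1[C@@H]42 | intermediate
27 | target N-oxide CNP0566793.5 | C[C@@H]1C[N@+]2([O-])[C@H]3C4=CCC[C@@H]4CC[C@@H]3[C@@]3(C)OC(=O)CC[C@]34CC[C@H]1[C@@H]42 | target

**Step count and risks**
Total steps: 12. Longest linear sequence: 10 steps (6 → 27, steps 3–12); enone 5 is made in 2 steps and joins at step 9.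

A point that shapes the route: in the target the nitrogen and the carbinol side chain on ring 5 are trans while the ring 6 methylene forces ring 5 out of its relaxed chair (twist-boat). The target is therefore the less stable arrangement at this fusion, and steps 9 and 10 rely on kinetic control (axial attack, then SN2 inversion) and not on equilibration.

The three steps most likely to fail:

1. Step 10 (the new ring closure). The allylic oxyphosphonium ion may ionise (SN1 would give the unstrained cis-fused isomer), react SN2' or eliminate, and the SN2 transition state must already pay for the twist-boat of ring 5. Fallback with known chemistry, setting out from 22 and returning at 24: Mitsunobu esterification of 22 with 4-nitrobenzoic acid (PPh3, DIAD, THF, 0 °C) inverts the allylic carbinol and gives the allylic 4-nitrobenzoate ester F2. Pd(PPh3)4 (5 mol%) with Et3N in THF at 50 °C then ionises F2 anti to the ester, and the tethered amine attacks the allyl ligand on the face opposite to palladium (Tsuji–Trost amination through zerovalent palladium, overall retention from F2). The nitrogen thus ends where the ester oxygen was, which is 24.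

2. Step 9 (aldol to a hindered, enolisable methyl ketone, and facial selectivity on the dienolate). Proton transfer or retro-aldol may win, and equatorial attack would give the wrong ring 5 methine. Fallback, setting out from 5 and 19 and returning at 21: 5 is converted with LiN(i-Pr)2 and Me3SiCl (THF, −78 °C) into the trimethylsilyl dienol ether F1. Mukaiyama aldol addition of F1 to 19 held as its TiCl4 complex (2.2 equiv TiCl4, CH2Cl2, −78 °C; the first equivalent ties up the amine) gives the aldol ketone 21 through an open transition state without a basic enolate. Reduction of 21 with NaBH4 and CeCl3 in MeOH at −78 °C, as in step 9, returns to 22.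

3. Step 11 (cationic lactonisation). The tertiary cation may lose a proton toward the ring 5 methine and scramble that centre, or rearrange. Fallback, setting out from 24 and returning at 26: Burgess reagent (benzene, 50 °C) dehydrates the tertiary carbinol by syn-elimination into the methyl group to the exocyclic alkene F3. Iodolactonisation of F3 as its trifluoroacetate salt (I2, MeCN, 0 °C) opens the iodonium ion at the tertiary carbon with the ester carbonyl, which loses isobutene, and gives the iodomethyl lactone F4, cis-fused for the same geometric reason as in step 11. Radical deiodination with Bu3SnH and AIBN (benzene, 80 °C) gives 26.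

**Further compounds**
F1 | step 9 | trimethyl{[(7aR)-2,6,7,7a-tetrahydro-1H-inden-4-yl]oxy}silane (silyl dienol ether of 5) | C[Si](C)(C)OC1=CCC[C@H]2CCC=C12
F2 | step 10 | 4-nitrobenzoate ester of 22 at the allylic secondary oxygen with inverted (4R) carbinol carbon | C[C@@H]1CN[C@H]2[C@@H]1CC[C@@]2(CCC(=O)OC(C)(C)C)C(C)(O)[C@H]1CC[C@H]2CCC=C2[C@@H]1OC(=O)c1ccc(cc1)[N+](=O)[O-]
F3 | step 11 | exocyclic alkene from 24 (tertiary carbinol replaced by a 1,1-disubstituted C=CH2; tert-butyl ester kept) | C[C@@H]1CN2[C@H]3C4=CCC[C@@H]4CC[C@@H]3C(=C)[C@]4(CCC(=O)OC(C)(C)C)CC[C@H]1[C@@H]42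
F4 | step 11 | iodomethyl lactone (26 with CH2I in place of the carbinol methyl group) | C[C@@H]1CN2[C@H]3C4=CCC[C@@H]4CC[C@@H]3[C@@]3(CI)OC(=O)CC[C@]34CC[C@H]1[C@@H]42
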